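**Labels.** The labels follow the target SMILES read left to right. The carbons are C1–C18 and C20–C26, the ring oxygen is O19, and the hydroxyl oxygen on C18 is not numbered. C4 carries the isopropenyl group. C7/C25 is the C/D fusion, C11/C24 the B/C fusion and C14/C26 the A/B fusion. C15 is CHMe, C18 the hemiketal carbon, C20 the OCH2, and C21=C22 the ring alkene.
- β face: isopropenyl, H25, Me12, Me16, O19.
- α face: H4, Me8, H24, H14, H15, H26, 18‑OH.

**Assumption.** Commercial (S)‑limonene and (R)‑3‑methylcyclopentanone are taken as enantiopure.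

## Retrosynthetic overview
1. Ring B and the THF hemiketal (C26–C21 and O19–C20) form in the last step by anodic cyclisation of a ring‑A silyl enol ether onto a homoallenyl arm on C24.
2. The silyl enol ether comes from 1,4‑hydrosilylation of a 3‑substituted 4‑methylcyclopentenone, with H14 delivered anti to Me16. The allene comes from a CH2CO2Me arm.
3. Ring C (C11–C24, which sets quaternary C11 and C24) forms by photoreductive coupling of a dienone δ‑carbon with an enoate β‑carbon.
4. The dienone comes from a Heck union of (S)‑4‑methylcyclopentenone (ring A, from (R)‑3‑methylcyclopentanone) with a vinyl iodide carried by the ring‑D aldehyde.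
5. Ring D comes from (S)‑limonene by ozonolysis, enolate alkylation, aldol ring contraction and anti Me‑cuprate addition. Ring order: D, then A attached, then C, then B/THF.

## Route

**Step 1**
Reactants: 1 prop‑2‑yn‑1‑ol
Product: 2 (E)‑3‑iodo‑2‑methylprop‑2‑en‑1‑ol
Conditions: Me3Al, Cp2ZrCl2 (cat.), CH2Cl2, 0 °C→rt; I2, THF, −30 °C
Reagents that add atoms: trimethylaluminium C[Al](C)C; iodine II
Why: Negishi Zr‑catalysed carboalumination is a syn addition that puts Me on the internal carbon, and iodinolysis proceeds with retention to give only the E‑vinyl iodide.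

**Step 2**
Reactants: 2
Product: 3 (E)‑3‑bromo‑1‑iodo‑2‑methylprop‑1‑ene
Conditions: CBr4, PPh3, CH2Cl2, 0 °C
Reagents that add atoms: carbon tetrabromide BrC(Br)(Br)Br
Why: The Appel reaction converts the primary allylic alcohol to the bromide without touching the vinyl iodide or its geometry.

**Step 3**
Reactants: 4 (R)‑3‑methylcyclopentanone
Product: 5 (R)‑trimethyl[(4‑methylcyclopent‑1‑en‑1‑yl)oxy]silane
Conditions: LDA, THF, −78 °C; TMSCl
Reagents that add atoms: chlorotrimethylsilane C[Si](C)(C)Cl
Why: Kinetic enolisation and silylation favour the CH2 remote from the methyl‑bearing carbon, and the minor regioisomer later gives achiral, separable 3‑methylcyclopentenone.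

**Step 4**
Reactants: 5
Product: 6 (S)‑4‑methylcyclopent‑2‑en‑1‑one
Conditions: Pd(OAc)2, MeCN, rt
Reagents that add atoms: none
Why: Saegusa–Ito oxidation gives the enone regiospecifically and leaves the purchased C15 stereocentre untouched.

**Step 5**
Reactants: 7 (S)‑(−)‑limonene
Product: 8 (S)‑7,7‑dimethoxy‑5‑(prop‑1‑en‑2‑yl)heptan‑2‑one
Conditions: O3 (1 equiv), CH2Cl2–MeOH, −78 °C; TsOH, rt; NaHCO3; Me2S
Reagents that add atoms: ozone [O-][O+]=O; methanol CO
Why: Schreiber‑type ozonolysis cleaves the more electron‑rich trisubstituted ring alkene and differentiates the two termini as ketone and acetal, while C4 is not involved.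

**Step 6**
Reactants: 8; 3
Product: 9 (1E,8S)‑1‑iodo‑10,10‑dimethoxy‑2‑methyl‑8‑(prop‑1‑en‑2‑yl)dec‑1‑en‑5‑one
Conditions: LDA, THF, −78 °C; 3, DMPU, −78→−20 °C
Reagents that add atoms: none (3 is the alkylating reactant)
Why: The kinetic methyl‑ketone enolate undergoes SN2 alkylation with the reactive allylic bromide and installs C10–C13 with the E‑vinyl iodide intact.

**Step 7**
Reactants: 9
Product: 10 (R)‑2‑[(E)‑4‑iodo‑3‑methylbut‑3‑en‑1‑yl]‑5‑(prop‑1‑en‑2‑yl)cyclopent‑1‑ene‑1‑carbaldehyde
Conditions: TFA–H2O, CHCl3, 0 °C; then piperidine, AcOH, PhH, 80 °C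
Reagents that add atoms: water O
Why: Acetal hydrolysis followed by enamine‑mediated intramolecular aldol condensation, the known limonene keto‑aldehyde ring contraction, closes ring D as the formylcyclopentene.

**Step 8**
Reactants: 10
Product: 11 (1R,2S,5S)‑2‑[(E)‑4‑iodo‑3‑methylbut‑3‑en‑1‑yl]‑2‑methyl‑5‑(prop‑1‑en‑2‑yl)cyclopentane‑1‑carbaldehyde
Conditions: Me2CuLi, TMSCl, Et2O–THF, −78 °C; then K2CO3, MeOH, rt
Reagents that add atoms: lithium dimethylcuprate [Li+].C[Cu-]C
Why: TMSCl‑accelerated Gilman conjugate addition, fast enough at −78 °C to spare the vinyl iodide, delivers Me8 anti to the C4 isopropenyl group and sets quaternary C7, and base equilibration places the CHO on C25 trans to the isopropenyl group.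

**Step 9**
Reactants: 11; 6 (3 equiv)
Product: 12 (1R,2S,5S)‑2‑methyl‑2‑{(E)‑3‑methyl‑4‑[(5S)‑5‑methyl‑3‑oxocyclopent‑1‑en‑1‑yl]but‑3‑en‑1‑yl}‑5‑(prop‑1‑en‑2‑yl)cyclopentane‑1‑carbaldehyde
Conditions: Pd(OAc)2 (10 mol %), Bu4NCl, KOAc, DMF, 50 °C
Reagents that add atoms: none
Why: In this Heck (Jeffery) alkenylation the vinyl‑Pd species inserts at the enone β‑carbon C14, and β‑H elimination via the Pd enolate gives the linearly conjugated dienone with retained E geometry and an untouched C15.

**Step 10**
Reactants: 12
Product: 13 methyl (E)‑3‑[(1R,2S,5S)‑2‑methyl‑2‑{(E)‑3‑methyl‑4‑[(5S)‑5‑methyl‑3‑oxocyclopent‑1‑en‑1‑yl]but‑3‑en‑1‑yl}‑5‑(prop‑1‑en‑2‑yl)cyclopentyl]prop‑2‑enoate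
Conditions: Ph3P=CHCO2Me, PhMe, 80 °C
Reagents that add atoms: methyl (triphenylphosphoranylidene)acetate COC(=O)C=P(c1ccccc1)(c1ccccc1)c1ccccc1
Why: The stabilised ylide in this Wittig reaction olefinates only the aldehyde (E‑selective) and adds C23/C22 as the second Michael acceptor.

**Step 11**
Reactants: 13
Product: 14 methyl {5,7a‑dimethyl‑5‑[((5S)‑5‑methyl‑3‑oxocyclopent‑1‑en‑1‑yl)methyl]‑3‑(prop‑1‑en‑2‑yl)octahydro‑1H‑inden‑4‑yl}acetate. This is a trans‑hydrindane with H25 β, Me8 α, H24 α (CH2CO2Me equatorial) and Me12 β/axial (CH2–ring A equatorial).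
Conditions: Ru(bpy)3Cl2 (2.5 mol %), HCO2H, i‑Pr2NEt, MeCN (5 mM), blue LED, rt; then Et3N
Reagents that add atoms: none
Why: Proposed new method: this is a vinylogous photoreductive enone cyclisation in which Ru(I) reduces the acid‑activated dienone to a hydroxypentadienyl radical, its tertiary δ‑terminus C11 adds 6‑exo to the enoate β‑carbon C24, the α‑ester radical is quenched by HAT, the dienol is conjugated to the enone by the mild amine, and a chair transition state with both planar π‑arms equatorial makes Me12 and H24 axial (trans‑anti‑trans); the closest known reactions are the Brønsted‑acid photocatalytic reductive cyclisation of tethered enones (β‑radical, mostly 5‑exo) and Baizer–Little electrohydrocyclisation.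

**Step 12**
Reactants: 14
Product: 15 triethylsilyl enol ether. It is 14 with ring A converted to cis‑4‑methyl‑3‑(C13H2)‑1‑(triethylsilyloxy)cyclopent‑1‑ene (H14 α, H15 α; C13 and Me16 both β).
Conditions: Et3SiH, RhCl(PPh3)3 (2 mol %), PhH, 50 °C
Reagents that add atoms: triethylsilane CC[SiH](CC)CC
Why: Ojima 1,4‑hydrosilylation delivers H to C14 from the face anti to Me16, which gives the contra‑steric C13/Me16 cis relationship, and it gives the C18=C26 enol ether regiospecifically while the ester and the 1,1‑disubstituted alkene are inert.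

**Step 13**
Reactants: 15
Product: 16 aldehyde (15 with the C24 arm as CH2CHO)
Conditions: DIBAL‑H (1.05 equiv), CH2Cl2, −78 °C; Rochelle salt
Reagents that add atoms: none
Why: Partial DIBAL reduction stops at the aldehyde at −78 °C, and the ring‑A ketone is masked as the TES enol ether.

**Step 14**
Reactants: 16
Product: 17 propargylic alcohol (C24 arm CH2CH(OH)C≡CH, about 1:1 at C22, which is inconsequential)
Conditions: HC≡CMgBr, THF, −78→0 °C
Reagents that add atoms: ethynylmagnesium bromide C#C[Mg]Br
Why: Grignard 1,2‑addition adds C21/C20, and the new carbinol centre is destroyed in the next step.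

**Step 15**
Reactants: 17
Product: 18 allene (C24 arm CH2CH=C=CH2)
Conditions: o‑nitrobenzenesulfonylhydrazide, PPh3, DEAD, THF, −15→23 °C
Reagents that add atoms: none
Why: In the Myers allene synthesis, Mitsunobu displacement, sulfinate loss and retro‑ene loss of N2 from the propargylic diazene give the terminal allene under near‑neutral conditions that the enol ether tolerates.

**Step 16**
Reactants: 18
Product: 19 variecolol
Conditions: RVC(+)/Pt(−), undivided cell, 8 mA (2.2 F mol⁻¹), Et4NOTs, 2,6‑lutidine, MeCN–H2O 19:1 (2 mM), rt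
Reagents that add atoms: water O
Why: Proposed new method: this is an anodic silyl enol ether/allene oxidative annulation that closes an eight‑membered ring, in which selective oxidation of the enol ether (far below the alkene and allene potentials) gives an electrophilic C26 radical cation that attacks the central allene carbon C21 (8‑endo, giving an allyl radical, with the trans‑diequatorial C13/C23 arms pre‑organised), a second oxidation gives the allyl cation, the C18 carbonyl oxygen closes on the primary terminus C20 and water caps C18, the tether on the β face of C14 delivers C21 to the β face of C26 (cis A/B), the ring enforces the C21=C22 geometry and the cis 5/5 fusion fixes C18; the closest known reactions are Moeller anodic olefin couplings (5–7‑membered rings, no allenes), Snider Mn(III)/Cu(II) 8‑endo cyclisations and Mn(III) dihydrofuran annulations.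

## Compound list
1 | prop‑2‑yn‑1‑ol | C#CCO | starting material
2 | (E)‑3‑iodo‑2‑methylprop‑2‑en‑1‑ol | OC/C(C)=C/I | intermediate
3 | (E)‑3‑bromo‑1‑iodo‑2‑methylprop‑1‑ene | BrC/C(C)=C/I | intermediate
4 | (R)‑3‑methylcyclopentanone | C[C@@H]1CCC(=O)C1 | starting material
5 | (R)‑TMS enol ether | C[C@@H]1CC=C(O[Si](C)(C)C)C1 | intermediate
6 | (S)‑4‑methylcyclopent‑2‑enone | C[C@@H]1C=CC(=O)C1 | intermediate
7 | (S)‑limonene | C=C(C)[C@H]1CCC(C)=CC1 | starting material
8 | keto acetal | C=C(C)[C@H](CC(OC)OC)CCC(C)=O | intermediate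
9 | alkylated keto acetal | C=C(C)[C@H](CC(OC)OC)CCC(=O)CC/C(C)=C/I | intermediate
10 | ring‑D enal | C=C(C)[C@H]1CCC(CC/C(C)=C/I)=C1C=O | intermediate
11 | ring‑D aldehyde (C7 quaternary) | C=C(C)[C@H]1CC[C@@](C)(CC/C(C)=C/I)[C@@H]1C=O | intermediate
12 | dienone aldehyde | C=C(C)[C@H]1CC[C@@](C)(CC/C(C)=C/C2=CC(=O)C[C@@H]2C)[C@@H]1C=O | intermediate
13 | dienone enoate | C=C(C)[C@H]1CC[C@@](C)(CC/C(C)=C/C2=CC(=O)C[C@@H]2C)[C@@H]1/C=C/C(=O)OC | intermediate
14 | C/D hydrindane enone ester | C=C(C)[C@H]1CC[C@@]2(C)CC[C@](C)(CC3=CC(=O)C[C@@H]3C)[C@@H](CC(=O)OC)[C@H]12 | intermediate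
15 | TES enol ether ester | C=C(C)[C@H]1CC[C@@]2(C)CC[C@](C)(C[C@@H]3C=C(O[Si](CC)(CC)CC)C[C@@H]3C)[C@@H](CC(=O)OC)[C@H]12 | intermediate
16 | TES enol ether aldehyde | C=C(C)[C@H]1CC[C@@]2(C)CC[C@](C)(C[C@@H]3C=C(O[Si](CC)(CC)CC)C[C@@H]3C)[C@@H](CC=O)[C@H]12 | intermediate
17 | propargylic alcohol | C=C(C)[C@H]1CC[C@@]2(C)CC[C@](C)(C[C@@H]3C=C(O[Si](CC)(CC)CC)C[C@@H]3C)[C@@H](CC(O)C#C)[C@H]12 | intermediate
18 | allene | C=C(C)[C@H]1CC[C@@]2(C)CC[C@](C)(C[C@@H]3C=C(O[Si](CC)(CC)CC)C[C@@H]3C)[C@@H](CC=C=C)[C@H]12 | intermediate
19 | variecolol | C=C(C)[C@H]1CC[C@@]2(C)CC[C@]3(C)C[C@H]4[C@@H](C)C[C@@]5(O)OC/C(=C/C[C@H]3[C@H]12)[C@@H]45 | target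

## Step count
- **Total steps:** 16.
- **Longest linear sequence:** 13 (steps 1, 2 and 6–16, from prop‑2‑yn‑1‑ol).
- **Other branches:** the (S)‑limonene branch (steps 5–16) is 12 steps. The (R)‑3‑methylcyclopentanone branch (steps 3, 4 and 9–16) is 10 steps.

## Steps most likely to fail
1. **Step 16 (new anodic 8‑ring/allene annulation).**
   - Risks:
     - Cyclisation may be slow relative to enone formation or hydrolysis.
     - The C26 facial outcome is untested.
     - Attack on the allene may take the wrong regiochemistry.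
     - Oxygen may close at C22 instead of C20.
   - Fallback (known chemistry):
     - Convert aldehyde 16 into a (Z)‑2‑iodoallyl silyl ether arm by iodo‑Wittig olefination with Ph3P=C(I)CH2OTBS.
     - Form C26–C21 by Pd(0)‑catalysed intramolecular ketone α‑alkenylation. The regiodefined enolate is released in situ from the TES enol ether with fluoride (CsF/Bu3SnF), which avoids an organolithium next to the vinyl iodide.
     - TBAF deprotection then gives spontaneous hemiketalisation.
2. **Step 11 (new vinylogous photoreductive cyclisation).**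
   - Risks: simple 1,6‑reduction of the dienone; sluggish addition of the stabilised tertiary radical.
   - Fallback (known chemistry), which reverses the roles of the two carbons:
     - Add propargylzinc bromide to aldehyde 12 and convert the C24 carbinol to its xanthate.
     - Close ring C by a conventional (TMS)3SiH/AIBN 6‑exo radical conjugate cyclisation of the C24 radical onto the dienone.
     - The arm then already carries the alkyne for a Crabbé homologation to the allene.
3. **Step 9 (Heck on a 4‑substituted cyclopentenone).**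
   - Risks: reductive Heck product; enone oligomerisation; erosion of C15.
   - Fallback: couple 11 and 6 by Ni‑catalysed reductive conjugate addition (Mn, TESCl) to the silyl enol ether. Then regenerate the unsaturation by Saegusa–Ito oxidation to give 12 (+1 step).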